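The disconnection on which everything rests is the bond between C-1' of ring A (the methoxy-bearing trioxygenated ring) and its ketone carbon. One BF3-mediated Friedel–Crafts/Fries acylation joins a complete benzyl-protected chalcone diaryl ether phenol to benzyl-protected (E)-p-coumaric acid, activated in the flask as its chloride. It exploits that C-1' is ortho to the 2'-OH and para to the 4'-OMe, that the carbon para to this OH is blocked by the C-5' aryloxy oxygen, and that the other three rings are deactivated by conjugated carbonyls. The precursor phenol arises by SNAr diaryl ether formation, Baeyer–Villiger oxidation and Claisen–Schmidt condensation; global debenzylation finishes the route.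

Key step: step 4

Remark on the chemistry: the target has no stereocentre and is achiral. Its only stereo-elements are the two E enone double bonds; one is set in step 3 and the other is bought in with acid 8. Compounds 1, 2, 6 and 8 are taken as purchasable.

Step 1
Reactants: 1 2',4'-dihydroxyacetophenone; 2 4-fluoro-3-methoxybenzaldehyde
Product: 3 4-(4-acetyl-3-hydroxyphenoxy)-3-methoxybenzaldehyde
Conditions: K2CO3 (2 equiv), DMSO, 100 °C, Ar
Reagents that add atoms: none
Why: Nucleophilic aromatic substitution (SNAr): the more acidic, non-chelated 4-OH of 1 is ionised selectively and displaces the fluoride activated by the para formyl group, while the phenoxide character of the ketone-bearing ring disfavours enolisation and thus aldol condensation.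

Step 2
Reactants: 3 4-(4-acetyl-3-hydroxyphenoxy)-3-methoxybenzaldehyde
Product: 5 1-[2-hydroxy-4-(4-hydroxy-2-methoxyphenoxy)phenyl]ethan-1-one, via aryl formate 4 (not isolated)
Conditions: mCPBA, CH2Cl2, 0 °C → rt; aq. NaHCO3/Na2S2O3 wash; then K2CO3 (cat.), MeOH, rt
Reagents that add atoms: mCPBA O=C(OO)c1cccc(Cl)c1
Why: Baeyer–Villiger (Dakin-type) oxidation: the aryl group with its para aryloxy donor migrates in the Criegee adduct of the aldehyde, which should react far faster than the hydrogen-bonded methyl ketone, and mild methanolysis of formate 4 frees the phenol.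

Step 3
Reactants: 5 1-[2-hydroxy-4-(4-hydroxy-2-methoxyphenoxy)phenyl]ethan-1-one; 6 4-(benzyloxy)benzaldehyde
Product: 7 (E)-3-[4-(benzyloxy)phenyl]-1-[2-hydroxy-4-(4-hydroxy-2-methoxyphenoxy)phenyl]prop-2-en-1-one
Conditions: KOH (50% aq.), EtOH, rt, Ar; then 1 M HCl, 0 °C
Reagents that add atoms: none
Why: Claisen–Schmidt aldol condensation: the methyl ketone enolate adds to the non-enolisable aldehyde 6 and E1cB loss of hydroxide gives the thermodynamically preferred E enone, the two phenols riding along as phenoxides and the benzyl ether being base-stable.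

Step 4
Reactants: 7 (E)-3-[4-(benzyloxy)phenyl]-1-[2-hydroxy-4-(4-hydroxy-2-methoxyphenoxy)phenyl]prop-2-en-1-one; 8 (E)-3-[4-(benzyloxy)phenyl]prop-2-enoic acid
Product: 11 (E)-3-[4-(benzyloxy)phenyl]-1-[5-(4-{(E)-3-[4-(benzyloxy)phenyl]prop-2-enoyl}-3-hydroxyphenoxy)-2-hydroxy-4-methoxyphenyl]prop-2-en-1-one, via acid chloride 9 (not isolated), via aryl cinnamate ester 10 (not isolated)
Conditions: 8 (1.3 equiv), (COCl)2 (1.3 equiv), DMF (cat.), ClCH2CH2Cl, rt; then 7, BF3·OEt2 (5 equiv), 0 → 65 °C; then H2O/MeOH, 50 °C
Reagents that add atoms: none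
Why: Oxalyl chloride turns acid 8 into acid chloride 9, which under BF3 O-acylates the free ring-A phenol of 7 to ester 10; BF3 then ionises the ester C–O bond and the acylium/boron phenoxide pair recombines at the ring carbon ortho to oxygen, product 11 staying coordinated to boron until the hydrolytic work-up. The closest known reaction type is the BF3-promoted Friedel–Crafts acylation/Fries rearrangement of phenols to o-hydroxyaryl ketones, as used for 2'-hydroxychalcones and deoxybenzoins. No ring is closed and no stereocentre is formed; both E enones should be carried through unchanged because neither stage touches the double bonds. The step needs site selectivity for the ring-A carbon that is ortho to OH and para to OMe: the carbon para to OH is blocked by the aryloxy group, the other ortho carbon is flanked by OH and OMe, and the resorcinol-derived ring and both benzyloxyphenyl rings are deactivated by their boron-complexed conjugated carbonyls. It also needs acyl transfer to outrun conjugate Friedel–Crafts addition to the enones, which the hard acylium electrophile and boron chelation of the 2'-oxygens (also blocking flavanone closure and a second acylation) should secure.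

Step 5
Reactants: 11 di-O-benzyl derivative of the target
Product: 12 target
Conditions: BCl3 (8 equiv), C6HMe5 (6 equiv), CH2Cl2, −78 °C; then MeOH, H2O
Reagents that add atoms: none
Why: Lewis-acid ether cleavage with a cation scavenger: BCl3 ionises the two benzyl C–O bonds at low temperature and pentamethylbenzene traps the benzyl cations, so no hydrogenation touches the enones, and the methyl ether, para and not ortho to its carbonyl, should stay intact.

Compound list
1 | 2',4'-dihydroxyacetophenone | CC(=O)c1ccc(O)cc1O | starting material
2 | 4-fluoro-3-methoxybenzaldehyde | COc1cc(C=O)ccc1F | starting material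
3 | 4-(4-acetyl-3-hydroxyphenoxy)-3-methoxybenzaldehyde | COc1cc(C=O)ccc1Oc1ccc(C(C)=O)c(O)c1 | intermediate
4 | 4-(4-acetyl-3-hydroxyphenoxy)-3-methoxyphenyl formate | COc1cc(OC=O)ccc1Oc1ccc(C(C)=O)c(O)c1 | intermediate (not isolated)
5 | 1-[2-hydroxy-4-(4-hydroxy-2-methoxyphenoxy)phenyl]ethan-1-one | COc1cc(O)ccc1Oc1ccc(C(C)=O)c(O)c1 | intermediate
6 | 4-(benzyloxy)benzaldehyde | O=Cc1ccc(OCc2ccccc2)cc1 | starting material
7 | (E)-3-[4-(benzyloxy)phenyl]-1-[2-hydroxy-4-(4-hydroxy-2-methoxyphenoxy)phenyl]prop-2-en-1-one | COc1cc(O)ccc1Oc1ccc(C(=O)/C=C/c2ccc(OCc3ccccc3)cc2)c(O)c1 | intermediate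
8 | (E)-3-[4-(benzyloxy)phenyl]prop-2-enoic acid | OC(=O)/C=C/c1ccc(OCc2ccccc2)cc1 | starting material
9 | (E)-3-[4-(benzyloxy)phenyl]prop-2-enoyl chloride | O=C(Cl)/C=C/c1ccc(OCc2ccccc2)cc1 | intermediate (not isolated)
10 | 4-(4-{(E)-3-[4-(benzyloxy)phenyl]prop-2-enoyl}-3-hydroxyphenoxy)-3-methoxyphenyl (E)-3-[4-(benzyloxy)phenyl]prop-2-enoate | COc1cc(OC(=O)/C=C/c2ccc(OCc3ccccc3)cc2)ccc1Oc1ccc(C(=O)/C=C/c2ccc(OCc3ccccc3)cc2)c(O)c1 | intermediate (not isolated)
11 | (E)-3-[4-(benzyloxy)phenyl]-1-[5-(4-{(E)-3-[4-(benzyloxy)phenyl]prop-2-enoyl}-3-hydroxyphenoxy)-2-hydroxy-4-methoxyphenyl]prop-2-en-1-one | COc1cc(O)c(C(=O)/C=C/c2ccc(OCc3ccccc3)cc2)cc1Oc1ccc(C(=O)/C=C/c2ccc(OCc3ccccc3)cc2)c(O)c1 | intermediate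
12 | target | COc1cc(O)c(C(=O)/C=C/c2ccc(O)cc2)cc1Oc1ccc(C(=O)/C=C/c2ccc(O)cc2)c(O)c1 | target

Total step count: 5
Longest linear sequence: 5 steps (1/2 → 3 → 5 → 7 → 11 → 12)

Steps most likely to fail

(a) The key acylation (step 4). The acyl transfer may stall at the O-acyl stage. It may also be overtaken by conjugate Friedel–Crafts addition of ring A to a boron-activated enone, or by acid-induced loss of a benzyl group. The fallback sets out from 5 and makes the same aryl–carbonyl bond with a two-carbon unit before any enone exists. Friedel–Crafts/Fries acetylation of 5 (Ac2O, BF3·OEt2, 80 °C; then H2O/MeOH), under the same regiochemical control, should give 1-[5-(4-acetyl-3-hydroxyphenoxy)-2-hydroxy-4-methoxyphenyl]ethan-1-one F1. A twofold Claisen–Schmidt condensation of this diketone with 6 (2.5 equiv, KOH, EtOH, rt) then comes back to the route at 11.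

(b) The diaryl ether formation (step 1). The 4-phenoxide of 1 is a weak nucleophile, so substitution may be slow. At the temperature then needed, aldol-type condensation between ketone and aldehyde or arylation at the chelated 2-OH may compete. The fallback sets out from 1 and makes the same C–O bond by a copper-catalysed oxidative Chan–Lam coupling with purchased (4-formyl-2-methoxyphenyl)boronic acid (Cu(OAc)2 cat., pyridine, 4 Å MS, CH2Cl2, air, rt). It runs without strong base or heat and comes back to the route at 3; this fallback makes no new compound (F0).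

(c) The global debenzylation (step 5). Benzyl cations may re-alkylate the electron-rich rings faster than the scavenger traps them. The methyl ether next to the diaryl ether oxygen may be cleaved through a bidentate boron complex, or acid may close a 2'-hydroxychalcone to its flavanone. The fallback sets out from 5 and carries the phenols as acetates, which are removed by mild base instead of a Lewis acid.
- BF3·OEt2-mediated Claisen–Schmidt condensation of 5 with purchased 4-acetoxybenzaldehyde (dioxane, rt) should give 4-{(E)-3-[2-hydroxy-4-(4-hydroxy-2-methoxyphenoxy)phenyl]-3-oxoprop-1-en-1-yl}phenyl acetate F2.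
- Purchased (E)-4-acetoxycinnamic acid with (COCl)2 and catalytic DMF gives 4-[(E)-3-chloro-3-oxoprop-1-en-1-yl]phenyl acetate F3.
- BF3-mediated acylation of the acetate chalcone with this acid chloride, under the conditions of step 4, should give the di-O-acetyl derivative of the target, F4.
- K2CO3 in MeOH at 0 °C then cleaves both acetates and comes back to the route at 12.

Further compounds
F1 | step 4 | 1-[5-(4-acetyl-3-hydroxyphenoxy)-2-hydroxy-4-methoxyphenyl]ethan-1-one | COc1cc(O)c(C(C)=O)cc1Oc1ccc(C(C)=O)c(O)c1
F0 | step 1 | none | none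
F2 | step 5 | 4-{(E)-3-[2-hydroxy-4-(4-hydroxy-2-methoxyphenoxy)phenyl]-3-oxoprop-1-en-1-yl}phenyl acetate | COc1cc(O)ccc1Oc1ccc(C(=O)/C=C/c2ccc(OC(C)=O)cc2)c(O)c1
F3 | step 5 | 4-[(E)-3-chloro-3-oxoprop-1-en-1-yl]phenyl acetate | CC(=O)Oc1ccc(/C=C/C(=O)Cl)cc1
F4 | step 5 | di-O-acetyl derivative of the target | COc1cc(O)c(C(=O)/C=C/c2ccc(OC(C)=O)cc2)cc1Oc1ccc(C(=O)/C=C/c2ccc(OC(C)=O)cc2)c(O)c1
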